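## Retrosynthetic overview

1. The ten-membered carbocycle is closed last, by intramolecular Ni/Cr (Nozaki–Hiyama–Kishi) addition of the C10 alkenyl iodide to the C1 aldehyde; this forms C1–C10, the C1 carbinol and the 10(14)-methylene.
2. The seco-aldehyde comes from angeloylation of C6–OH after a Zn-Barbier union (C6–C7) of a 3-(bromomethyl)butenolide with an α,β-epoxy aldehyde; this step creates the α-methylene-γ-lactone, C6 and C7.
3. The bromomethyl butenolide (C7–C14) comes from ring-closing metathesis of a 2-(bromomethyl)acrylate; its C8 centre comes from (S)-epichlorohydrin plus a 1-silylvinyl Grignard reagent.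
4. The epoxy aldehyde (C1–C6, C15) comes from Sharpless epoxidation of a Z-allylic alcohol made from neryl acetate (sets C4, C5).
5. Ring order: oxirane and butenolide (separate branches), then butenolide converted to α-methylene lactone at the union, then the ten-membered ring.

Assumption: locants C1–C15 are germacrane locants with the lactone oxygen on C8 and the angelate on C6; in this numbering the target is (1S,4R,5S,6S,7R,8S).

## Route

### Branch A: epoxy aldehyde (C1–C6)

Step 1
Reactants: 1 neryl acetate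
Product: 3 (2Z)-6-hydroxy-3-methylhex-2-en-1-yl acetate, via aldehyde 2 (not isolated)
Conditions: O3 (1.0 equiv, Sudan III end point), pyridine, CH2Cl2, −78 °C; then NaBH4, MeOH, −78 → 0 °C
Reagents that add atoms: ozone, [O-][O+]=O
Why: Chemoselective ozonolysis, because the electron-rich remote trisubstituted alkene reacts much faster than the acetate-deactivated allylic alkene, and the aldehyde is reduced in the same pot (no stereocentre formed, Z-alkene untouched).

Step 2
Reactants: 3 (2Z)-6-hydroxy-3-methylhex-2-en-1-yl acetate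
Product: 4 (2Z)-6-[(tert-butyldimethylsilyl)oxy]-3-methylhex-2-en-1-yl acetate
Conditions: TBSCl, imidazole, DMF, 0 °C → rt
Reagents that add atoms: tert-butyldimethylsilyl chloride, CC(C)(C)[Si](C)(C)Cl
Why: Standard silylation of the unhindered primary alcohol, which masks the future C1 aldehyde.

Step 3
Reactants: 4 (2Z)-6-[(tert-butyldimethylsilyl)oxy]-3-methylhex-2-en-1-yl acetate
Product: 5 (2Z)-6-[(tert-butyldimethylsilyl)oxy]-3-methylhex-2-en-1-ol
Conditions: K2CO3 (cat.), MeOH, 0 °C → rt
Reagents that add atoms: none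
Why: Base-catalysed transesterification (methanolysis) removes the acetate while the TBS ether and the Z-alkene are stable.

Step 4
Reactants: 5 (2Z)-6-[(tert-butyldimethylsilyl)oxy]-3-methylhex-2-en-1-ol
Product: 6 [(2S,3R)-3-{3-[(tert-butyldimethylsilyl)oxy]propyl}-3-methyloxiran-2-yl]methanol
Conditions: Ti(OiPr)4 (10 mol%), L-(+)-diethyl tartrate (12 mol%), t-BuOOH, 4 Å MS, CH2Cl2, −20 °C
Reagents that add atoms: tert-butyl hydroperoxide, CC(C)(C)OO
Why: Sharpless asymmetric epoxidation of a nerol-type Z-allylic alcohol, where L-(+)-tartrate gives the (2S,3R)-epoxide (C5 and C4 of the target, about 90–94% ee; the minor enantiomer is removed as a diastereomer after step 12).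

Step 5
Reactants: 6 [(2S,3R)-3-{3-[(tert-butyldimethylsilyl)oxy]propyl}-3-methyloxiran-2-yl]methanol
Product: 7 (2R,3R)-3-{3-[(tert-butyldimethylsilyl)oxy]propyl}-3-methyloxirane-2-carbaldehyde
Conditions: Dess–Martin periodinane, NaHCO3, CH2Cl2, 0 °C → rt; used directly
Reagents that add atoms: none
Why: Buffered Dess–Martin oxidation gives the epoxy aldehyde without epimerisation or epoxide opening (the descriptor at C2 changes only through CIP priorities).

### Branch B: bromomethyl butenolide (C7–C14)

Step 6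
Reactants: 8 (S)-epichlorohydrin; 9 (1-bromoethenyl)trimethylsilane
Product: 11 (2S)-1-chloro-4-(trimethylsilyl)pent-4-en-2-ol, via Grignard reagent 10 (not isolated)
Conditions: 9, Mg, THF, reflux; then CuI (10 mol%), 8, THF, −30 → 0 °C; aq NH4Cl
Reagents that add atoms: none
Why: Copper-catalysed Grignard opening of the epoxide at its terminal carbon leaves the chiral-pool stereocentre (future C8) untouched and brings in C10 as a vinylsilane.

Step 7
Reactants: 11 (2S)-1-chloro-4-(trimethylsilyl)pent-4-en-2-ol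
Product: 13 (3S)-5-(trimethylsilyl)hexa-1,5-dien-3-ol, via epoxide 12 (not isolated)
Conditions: Me3S+ I− (4 equiv), n-BuLi (3.8 equiv), THF, −10 °C → rt
Reagents that add atoms: trimethylsulfonium iodide, C[S+](C)C.[I-]
Why: Base closes the chlorohydrin to the epoxide, and dimethylsulfonium methylide opens it at CH2 and eliminates Me2S (sulfonium-ylide one-carbon homologation to an allylic alcohol); the carbinol centre is not touched.

Step 8
Reactants: 14 2-(bromomethyl)prop-2-enoic acid
Product: 15 2-(bromomethyl)prop-2-enoyl chloride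
Conditions: (COCl)2, DMF (cat.), CH2Cl2, 0 °C → rt; concentrate
Reagents that add atoms: oxalyl chloride, O=C(Cl)C(=O)Cl
Why: Vilsmeier-catalysed acid chloride formation gives an acylating agent that needs no nucleophilic catalyst, which would attack the allylic bromide.

Step 9
Reactants: 13 (3S)-5-(trimethylsilyl)hexa-1,5-dien-3-ol; 15 2-(bromomethyl)prop-2-enoyl chloride
Product: 16 (3S)-5-(trimethylsilyl)hexa-1,5-dien-3-yl 2-(bromomethyl)prop-2-enoate
Conditions: i-Pr2NEt, CH2Cl2, −40 → 0 °C
Reagents that add atoms: none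
Why: O-acylation with an acid chloride and a hindered, non-nucleophilic base spares the SN2′-prone allylic bromide and retains the carbinol configuration.

Step 10
Reactants: 16 (3S)-5-(trimethylsilyl)hexa-1,5-dien-3-yl 2-(bromomethyl)prop-2-enoate
Product: 17 (5S)-3-(bromomethyl)-5-[2-(trimethylsilyl)prop-2-en-1-yl]furan-2(5H)-one
Conditions: Grubbs II (5 mol%), CH2Cl2 (5 mM), 40 °C
Reagents that add atoms: none
Why: Ring-closing metathesis between the vinyl group and the acrylate alkene forms the five-membered butenolide with loss of ethene, the bulky 1,1-disubstituted vinylsilane being inert to the catalyst.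

Step 11
Reactants: 17 (5S)-3-(bromomethyl)-5-[2-(trimethylsilyl)prop-2-en-1-yl]furan-2(5H)-one
Product: 18 (5S)-3-(bromomethyl)-5-(2-iodoprop-2-en-1-yl)furan-2(5H)-one
Conditions: N-iodosuccinimide (1.5 equiv), MeCN/ClCH2CN 4:1, 0 °C → rt, dark
Reagents that add atoms: N-iodosuccinimide, O=C1CCC(=O)N1I
Why: Iododesilylation (ipso substitution through a β-silyl cation) gives the 2-iodoalkene, the electron-poor butenolide alkene and the allylic bromide being unreactive to NIS.

### Union and ring closure

Step 12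
Reactants: 18 (5S)-3-(bromomethyl)-5-(2-iodoprop-2-en-1-yl)furan-2(5H)-one; 7 (2R,3R)-3-{3-[(tert-butyldimethylsilyl)oxy]propyl}-3-methyloxirane-2-carbaldehyde
Product: 19 (4S,5S)-4-[(S)-{(2S,3R)-3-[3-(tert-butyldimethylsilyloxy)propyl]-3-methyloxiran-2-yl}(hydroxy)methyl]-5-(2-iodoprop-2-en-1-yl)-3-methylideneoxolan-2-one
Conditions: activated Zn dust (4 equiv), THF/sat. aq NH4Cl 4:1, 0 °C, 18 (1.2 equiv)
Reagents that add atoms: none
Why: Zn-Barbier 2-(alkoxycarbonyl)allylation in which Zn inserts only into the allylic C–Br bond and the ring carbon (C7) attacks the aldehyde: C7 forms anti to the C8 side chain (trans lactone), C6 follows from a chair Zimmerman–Traxler transition state with the ring-locked E-type allylzinc, and this is matched with Felkin–Anh/Cornforth addition to the epoxy aldehyde (C5/C6 erythro).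

Step 13
Reactants: 19 (the C6 carbinol from step 12); 20 angelic acid
Product: 22 (S)-{(2S,3R)-3-[3-(tert-butyldimethylsilyloxy)propyl]-3-methyloxiran-2-yl}[(2S,3R)-2-(2-iodoprop-2-en-1-yl)-4-methylidene-5-oxooxolan-3-yl]methyl (2Z)-2-methylbut-2-enoate, via mixed anhydride 21 (not isolated)
Conditions: 20, 2,4,6-trichlorobenzoyl chloride, Et3N, toluene, rt; filter; then 19, toluene, 80 °C
Reagents that add atoms: none
Why: Yamaguchi-type mixed-anhydride esterification run without DMAP acylates the hindered C6–OH at the less hindered angeloyl carbonyl and avoids Z→E isomerisation to the tiglate; C6 is retained.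

Step 14
Reactants: 22 (the silyl-protected angelate from step 13)
Product: 23 (S)-[(2S,3R)-3-(3-hydroxypropyl)-3-methyloxiran-2-yl][(2S,3R)-2-(2-iodoprop-2-en-1-yl)-4-methylidene-5-oxooxolan-3-yl]methyl (2Z)-2-methylbut-2-enoate
Conditions: HF·pyridine, excess pyridine, THF, 0 °C
Reagents that add atoms: none
Why: Pyridine-buffered fluoride desilylation cleaves the primary TBS ether under conditions that leave the trisubstituted epoxide, the angelate and the α-methylene lactone intact.

Step 15
Reactants: 23 (the primary alcohol from step 14)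
Product: 24 (S)-[(2S,3R)-3-methyl-3-(3-oxopropyl)oxiran-2-yl][(2S,3R)-2-(2-iodoprop-2-en-1-yl)-4-methylidene-5-oxooxolan-3-yl]methyl (2Z)-2-methylbut-2-enoate
Conditions: Dess–Martin periodinane, NaHCO3, CH2Cl2, 0 °C → rt
Reagents that add atoms: none
Why: Neutral Dess–Martin oxidation gives the C1 aldehyde without touching the alkenyl iodide, the epoxide or the enoates.

Step 16
Reactants: 24 (the seco iodo-aldehyde from step 15)
Product: 25 (1S,4R,5S,6S,7R,8S)-6-angeloyloxy-4,5-epoxy-1-hydroxygermacra-10(14),11(13)-dien-12,8-olide (target)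
Conditions: CrCl2 (6 equiv), Kishi oxazoline–sulfonamide ligand (6.6 equiv, the antipode that directs Re-face addition; the sense of induction of a given antipode is not assigned here and is fixed in a model coupling), Et3N, NiCl2·neocuproine (0.2 equiv), MeCN, rt, slow addition of 24 to 2 mM
Reagents that add atoms: none
Why: Nozaki–Hiyama–Kishi macrocyclisation, in which Ni inserts into the alkenyl C–I bond, transmetalation to Cr(III) and aldehyde-selective addition close the ten-membered ring and create the 2-methylene allylic alcohol, C1 (S) being set by Re-face addition under control of the chiral Cr–sulfonamide complex on an α-unbranched aldehyde.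

## Compound list

1 | neryl acetate, (2Z)-3,7-dimethylocta-2,6-dien-1-yl acetate | CC(C)=CCC/C(C)=C\COC(C)=O | starting material
2 | (2Z)-3-methyl-6-oxohex-2-en-1-yl acetate | O=CCC/C(C)=C\COC(C)=O | intermediate
3 | (2Z)-6-hydroxy-3-methylhex-2-en-1-yl acetate | OCCC/C(C)=C\COC(C)=O | intermediate
4 | (2Z)-6-[(tert-butyldimethylsilyl)oxy]-3-methylhex-2-en-1-yl acetate | CC(C)(C)[Si](C)(C)OCCC/C(C)=C\COC(C)=O | intermediate
5 | (2Z)-6-[(tert-butyldimethylsilyl)oxy]-3-methylhex-2-en-1-ol | CC(C)(C)[Si](C)(C)OCCC/C(C)=C\CO | intermediate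
6 | [(2S,3R)-3-{3-[(tert-butyldimethylsilyl)oxy]propyl}-3-methyloxiran-2-yl]methanol | CC(C)(C)[Si](C)(C)OCCC[C@@]1(C)O[C@H]1CO | intermediate
7 | (2R,3R)-3-{3-[(tert-butyldimethylsilyl)oxy]propyl}-3-methyloxirane-2-carbaldehyde | CC(C)(C)[Si](C)(C)OCCC[C@@]1(C)O[C@H]1C=O | intermediate
8 | (S)-epichlorohydrin, (2S)-2-(chloromethyl)oxirane | ClC[C@@H]1CO1 | starting material
9 | (1-bromoethenyl)trimethylsilane | C=C(Br)[Si](C)(C)C | starting material
10 | [1-(trimethylsilyl)ethenyl]magnesium bromide | C=C([Mg]Br)[Si](C)(C)C | intermediate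
11 | (2S)-1-chloro-4-(trimethylsilyl)pent-4-en-2-ol | ClC[C@@H](O)CC(=C)[Si](C)(C)C | intermediate
12 | (2S)-2-[2-(trimethylsilyl)prop-2-en-1-yl]oxirane | C1O[C@H]1CC(=C)[Si](C)(C)C | intermediate
13 | (3S)-5-(trimethylsilyl)hexa-1,5-dien-3-ol | C=C[C@@H](O)CC(=C)[Si](C)(C)C | intermediate
14 | 2-(bromomethyl)prop-2-enoic acid | C=C(CBr)C(=O)O | starting material
15 | 2-(bromomethyl)prop-2-enoyl chloride | C=C(CBr)C(=O)Cl | intermediate
16 | (3S)-5-(trimethylsilyl)hexa-1,5-dien-3-yl 2-(bromomethyl)prop-2-enoate | C=C[C@@H](OC(=O)C(=C)CBr)CC(=C)[Si](C)(C)C | intermediate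
17 | (5S)-3-(bromomethyl)-5-[2-(trimethylsilyl)prop-2-en-1-yl]furan-2(5H)-one | O=C1O[C@@H](CC(=C)[Si](C)(C)C)C=C1CBr | intermediate
18 | (5S)-3-(bromomethyl)-5-(2-iodoprop-2-en-1-yl)furan-2(5H)-one | O=C1O[C@@H](CC(I)=C)C=C1CBr | intermediate
19 | (4S,5S)-4-[(S)-{(2S,3R)-3-[3-(tert-butyldimethylsilyloxy)propyl]-3-methyloxiran-2-yl}(hydroxy)methyl]-5-(2-iodoprop-2-en-1-yl)-3-methylideneoxolan-2-one | C=C1C(=O)O[C@@H](CC(I)=C)[C@@H]1[C@H](O)[C@@H]2O[C@]2(C)CCCO[Si](C)(C)C(C)(C)C | intermediate
20 | angelic acid, (2Z)-2-methylbut-2-enoic acid | C/C=C(/C)C(=O)O | starting material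
21 | (2Z)-2-methylbut-2-enoic 2,4,6-trichlorobenzoic anhydride | C/C=C(/C)C(=O)OC(=O)c1c(Cl)cc(Cl)cc1Cl | intermediate
22 | (S)-{(2S,3R)-3-[3-(tert-butyldimethylsilyloxy)propyl]-3-methyloxiran-2-yl}[(2S,3R)-2-(2-iodoprop-2-en-1-yl)-4-methylidene-5-oxooxolan-3-yl]methyl (2Z)-2-methylbut-2-enoate | C=C1C(=O)O[C@@H](CC(I)=C)[C@@H]1[C@H](OC(=O)/C(C)=C\C)[C@@H]2O[C@]2(C)CCCO[Si](C)(C)C(C)(C)C | intermediate
23 | (S)-[(2S,3R)-3-(3-hydroxypropyl)-3-methyloxiran-2-yl][(2S,3R)-2-(2-iodoprop-2-en-1-yl)-4-methylidene-5-oxooxolan-3-yl]methyl (2Z)-2-methylbut-2-enoate | C=C1C(=O)O[C@@H](CC(I)=C)[C@@H]1[C@H](OC(=O)/C(C)=C\C)[C@@H]2O[C@]2(C)CCCO | intermediate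
24 | (S)-[(2S,3R)-3-methyl-3-(3-oxopropyl)oxiran-2-yl][(2S,3R)-2-(2-iodoprop-2-en-1-yl)-4-methylidene-5-oxooxolan-3-yl]methyl (2Z)-2-methylbut-2-enoate | C=C1C(=O)O[C@@H](CC(I)=C)[C@@H]1[C@H](OC(=O)/C(C)=C\C)[C@@H]2O[C@]2(C)CCC=O | intermediate
25 | (1S,4R,5S,6S,7R,8S)-6-angeloyloxy-4,5-epoxy-1-hydroxygermacra-10(14),11(13)-dien-12,8-olide | C=C1C(=O)O[C@H]2CC(=C)[C@@H](O)CC[C@@]3(C)O[C@H]3[C@@H](OC(=O)/C(C)=C\C)[C@H]12 | target

## Step count and risks

Total step count: 16 (branch A: steps 1–5; branch B: steps 6, 7, 9, 10, 11 with side step 8; union: steps 12–16).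
Longest linear sequence: 10 steps (1–5 then 12–16; the epichlorohydrin branch 6, 7, 9, 10, 11 then 12–16 is equally long).

The three steps most likely to fail:

Step 16 (macrocyclisation). A ten-membered ring is strained, and the face selectivity at C1 may be dictated by the ring conformation and not by the ligand. The fallback sets C1 by ketone reduction instead of by the C–C bond formation. It sets out from 24: the ring is closed with unliganded CrCl2 and catalytic NiCl2 in DMSO at 2 mM, and whatever C1 carbinol forms is taken on, in the unfavourable case the (1R)-carbinol epimer of the target F3. Dess–Martin oxidation gives the cross-conjugated ten-membered 1-oxo enone F4. Reduction with (R)-Me-CBS and catecholborane at −78 °C (alkenyl as the large group; Luche reduction as the substrate-controlled alternative) comes back to the route at 25.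

Step 12 (Barbier union). Three control elements must cooperate, and the aldehyde may react through the other carbonyl face to give the C6 epimer. The fallback keeps the C–C bond and corrects C6 during ester formation. It sets out from 18 and 7 and takes the C6-epimeric (R)-carbinol F1. A Mitsunobu reaction of this alcohol with angelic acid 20 (PPh3, DIAD, toluene, 0 °C) installs the angelate with inversion and comes back to the route at 22.

Step 13 (angeloylation). The C6–OH is hindered, angelates isomerise easily to tiglates, and base could trigger translactonisation to the C6 oxygen. The fallback builds the Z double bond on the substrate. It sets out from 19: DCC/DMAP coupling with 2-[bis(2,2,2-trifluoroethoxy)phosphoryl]propanoic acid gives the phosphonopropionate ester F2. A Still–Gennari olefination (KHMDS, 18-crown-6, THF, −78 °C, acetaldehyde) then forms the (Z)-2-methylbut-2-enoate and comes back to the route at 22.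

## Further compounds

F1 | step 12 | (4S,5S)-4-[(R)-{(2S,3R)-3-[3-(tert-butyldimethylsilyloxy)propyl]-3-methyloxiran-2-yl}(hydroxy)methyl]-5-(2-iodoprop-2-en-1-yl)-3-methylideneoxolan-2-one | C=C1C(=O)O[C@@H](CC(I)=C)[C@@H]1[C@@H](O)[C@@H]2O[C@]2(C)CCCO[Si](C)(C)C(C)(C)C
F2 | step 13 | (S)-{(2S,3R)-3-[3-(tert-butyldimethylsilyloxy)propyl]-3-methyloxiran-2-yl}[(2S,3R)-2-(2-iodoprop-2-en-1-yl)-4-methylidene-5-oxooxolan-3-yl]methyl 2-[bis(2,2,2-trifluoroethoxy)phosphoryl]propanoate | C=C1C(=O)O[C@@H](CC(I)=C)[C@@H]1[C@H](OC(=O)C(C)P(=O)(OCC(F)(F)F)OCC(F)(F)F)[C@@H]2O[C@]2(C)CCCO[Si](C)(C)C(C)(C)C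
F3 | step 16 | (1R,4R,5S,6S,7R,8S)-6-angeloyloxy-4,5-epoxy-1-hydroxygermacra-10(14),11(13)-dien-12,8-olide | C=C1C(=O)O[C@H]2CC(=C)[C@H](O)CC[C@@]3(C)O[C@H]3[C@@H](OC(=O)/C(C)=C\C)[C@H]12
F4 | step 16 | (4R,5S,6S,7R,8S)-6-angeloyloxy-4,5-epoxy-1-oxogermacra-10(14),11(13)-dien-12,8-olide | C=C1C(=O)O[C@H]2CC(=C)C(=O)CC[C@@]3(C)O[C@H]3[C@@H](OC(=O)/C(C)=C\C)[C@H]12
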